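Starting material is the entry you follow through Tuesday's and Monday's flasks, and with 0.68 M of it there is less than of partner at 2.04 M, which makes it the limiting reagent of that pair.

| flask | starting material | partner | protic impurity | free catalyst | remark | time |
|---|---|---|---|---|---|---|
| north-west | 0.34 M | 2.04 M | 0.204 M | 3.4 mM | run made earlier |  |
| west | 1.4 M | 2.04 M | 0.204 M | 3.4 mM | run made earlier |  |
| Tuesday's | 0.68 M | 2.04 M | 0.204 M | 3.4 mM |  | 10 h |
| Monday's | 0.68 M | 2.04 M | 0.204 M | 3.4 mM |  | 20 h |

| run | time / h | product / % | starting material / % | catalyst intermediate D / % | catalyst intermediate B / % |
|---|---|---|---|---|---|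
| north-west | 0.667 | 6 | 94 | 0 | 2 |
| north-west | 1.33 | 9 | 93 | 0 | 0 |
| north-west | 3.00 | 16 | 81 | 1 | 0 |
| north-west | 8.00 | 45 | 59 | 0 | 0 |
| west | 0.667 | 1 | 98 | 2 | 3 |
| west | 1.33 | 4 | 100 | 2 | 1 |
| west | 3.00 | 3 | 96 | 1 | 0 |
| west | 8.00 | 11 | 86 | 2 | 1 |

(standard deviation of a reading: 2 percentage points)



- which of these there is most of at the end, counted by the starting material in it, Tuesday's (starting material / catalyst intermediate B / catalyst intermediate D / product)
- which of these there is most of at the end, counted by the starting material in it, Monday's (starting material / catalyst intermediate B / catalyst intermediate D / product)
- the largest of these amounts at the end, in percent of the starting material charged, Tuesday's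
- the largest of these amounts at the end, in percent of the starting material charged, Monday's

Take as the zero of the scale the first-order case, in which runs of different charge convert the same percent in the same hours. At 8.00 h the north-west run reads 45% product and the west run 11%, far from that zero, but in concentration these come to 0.153 M and 0.154 M. So I keep their mean per hour, 0.0192 M/h, as the molar output, the product made per hour at these catalyst and partner charges.

Now the books, in my own reckoning. In Tuesday's flask at 10 h, product takes 28.2% of the charge, the catalyst can bind at most 0.500%, and the remaining 71.3% is starting material. In Monday's flask at 20 h, product takes 56.5% and starting material keeps 43.1%. That is 0.293 M, more than the 0.201 M read at the end of the north-west run, so by this reckoning Monday's flask stays inside the range the output was read over.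

The forecast names starting material at 72% (66% to 78%) for Tuesday's flask and product at 54% (50% to 64%) for Monday's, calling the rate “essentially zero order in starting material, so the catalyst looks saturated”. Its Monday figure stands lower than mine, as it allows for partner depletion or catalyst ageing.

Tuesday's flask gives starting material at 71.2%, and Monday's gives product at 55.3%.

    catalyst intermediate E → free catalyst + product (k = 1300 /h)
    catalyst intermediate D ⇌ released group + catalyst intermediate E (K = 0.580 M, k = 8.20 /h)
    catalyst intermediate A → catalyst intermediate B (k = 56.0 /h)
    catalyst intermediate C → catalyst intermediate D (k = 900 /h)
    partner + catalyst intermediate B → catalyst intermediate C (k = 26.0 /M/h)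
    partner + protic impurity → quenched reagent (k = 9.00 /M/h)
    starting material + free catalyst ⇌ catalyst intermediate A (K = 17.0 /M, k = 170 /M/h)

In Tuesday's flask at 10.0 h, the exchange of starting material and free catalyst with catalyst intermediate A, by this step alone and both ways together, relaxes with a half-life of 0.450 min, short against the 10 h. At that time in Tuesday's flask, catalyst intermediate D, the resting state, holds 68.0% of the catalyst charged, more than any other form, and 7.96% is free. Between 10.0 h and 20.0 h, Monday's flask makes 0.0184 M/h of product, less than the molar output of 0.0192 M/h read from the earlier runs. For Tuesday's flask read at 25.0 h, that output reckons 70.5% product, and the flask holds 68.1%.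

The readings stem from a simulated flask on assumed constants, and the scatter is random.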